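**Retrosynthetic overview**
1. Target ⇒ open the 4-pyranone C-ring (O1–C2 bond, C3–OH). This gives an unprotected 2',4',6'-trihydroxy-3',5'-diprenylchalcone that already carries the chromene B-ring; forward, chalcone → flavanone → dihydroflavonol → flavonol runs in one flask.
2. Chalcone ⇒ cut Cα=Cβ: 3,5-diprenylphloroacetophenone + 2,2-dimethyl-2H-chromene-7-carbaldehyde.
3. Chromene aldehyde ⇒ retro-oxa-6π (O–CMe2 bond) to an o-quinone methide ⇒ its hydrate, a styryl tertiary alcohol ⇒ 3-hydroxy-4-iodobenzaldehyde + 2-methylbut-3-en-2-ol.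
4. Diprenylphloroacetophenone ⇒ phloroacetophenone + 2 × prenyl bromide (prenyltransferase-like C-alkylation).
5. Ring order: both benzene rings are bought. The dimethylpyran ring is closed first (step 2) and the pyranone C-ring last (step 3).

Assumption: the SMILES has no stereocentre and no stereogenic double bond, so the target is achiral and needs no enantiocontrol. The two stereocentres that appear transiently in step 3 are racemic and vanish on aromatisation.

**Step 1**
Reactants: 1 2,4,6-trihydroxyacetophenone (phloroacetophenone); 2 prenyl bromide (1-bromo-3-methylbut-2-ene, 2.1 equiv)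
Product: 3 3,5-diprenylphloroacetophenone
Conditions: KOH (2.2 equiv), H2O, 0 °C → rt, N2
Reagents that add atoms: none
Why: Phenolate C-alkylation (biomimetic aromatic prenylation): water hydrogen-bonds the phenolate oxygens, so the soft allylic bromide is attacked by the two equivalent, highly nucleophilic ring carbons C3/C5, limiting 2 to about 2 equiv holds back gem-dialkylation, and no stereocentre is formed.

**Step 2**
Reactants: 4 3-hydroxy-4-iodobenzaldehyde; 5 2-methylbut-3-en-2-ol (1.5 equiv)
Product: 8 2,2-dimethyl-2H-chromene-7-carbaldehyde, via Heck allylic alcohol 6 (not isolated), via o-quinone methide 7 (not isolated)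
Conditions: Pd(OAc)2 (3 mol %), n-Bu4NCl (1 equiv), NaHCO3 (1.2 equiv), DMF, 70 °C; then p-TsOH·H2O (0.4 equiv), same flask, 80 °C
Reagents that add atoms: none
Why: Mizoroki–Heck arylation (Jeffery conditions) places the aryl group on the terminal CH2 of 5, and because the carbinol carbon bears no hydrogen, β-hydride elimination can only give the (E)-styryl tertiary alcohol 6; acid then ionises this doubly activated alcohol, loss of the phenolic proton gives the same o-quinone methide 7 that oxidation of an o-prenylphenol would give, and its oxa-6π electrocyclisation closes the dimethylpyran ring with the regiochemistry fixed by the C–I position (no stereocentre).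

**Step 3**
Reactants: 3 3,5-diprenylphloroacetophenone; 8 2,2-dimethyl-2H-chromene-7-carbaldehyde (1.05 equiv)
Product: 12 target, via chalcone 9 (not isolated), via flavanone 10 (not isolated), via dihydroflavonol 11 (not isolated)
Conditions: pyrrolidine (1.0 equiv), degassed EtOH, 60 °C, Ar; cool to 0 °C, then 2 M aq NaOH (6 equiv), 30 % H2O2 (5 equiv), same flask, 0 °C → rt; 1 M HCl to pH 5 at 0 °C
Reagents that add atoms: hydrogen peroxide, OO
Why: Proposed new method: this telescopes, without protecting groups, two known reaction types, the amine-catalysed Claisen–Schmidt/oxa-Michael (Kabbe-type) flavanone synthesis and the Algar–Flynn–Oyamada oxidation; iminium activation of 8 avoids the unreactive phenolate polyanion of 3 (all its ring carbons are blocked, so only the acetyl CH3 can condense productively), the symmetric 2',6'-diol of 9 closes to a single flavanone 10, alkaline H2O2 hydroxylates the flavanone/chalcone enolate at C3 to the racemic trans-dihydroflavonol 11 and dehydrogenates it, the free chelated 6'-OH keeps the aryl ketone planar and so should favour six-ring closure over the aurone path known for 6'-alkoxychalcones, nucleophilic HOO⁻ does not touch the three electron-rich alkenes, and both transient stereocentres are erased in the aromatic pyranone.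

**Compound list**
1 | 2,4,6-trihydroxyacetophenone | CC(=O)c1c(O)cc(O)cc1O | starting material
2 | prenyl bromide (1-bromo-3-methylbut-2-ene) | CC(C)=CCBr | starting material
3 | 3,5-diprenylphloroacetophenone, 1-[2,4,6-trihydroxy-3,5-bis(3-methylbut-2-en-1-yl)phenyl]ethan-1-one | CC(=O)c1c(O)c(CC=C(C)C)c(O)c(CC=C(C)C)c1O | intermediate
4 | 3-hydroxy-4-iodobenzaldehyde | O=Cc1ccc(I)c(O)c1 | starting material
5 | 2-methylbut-3-en-2-ol | C=CC(C)(C)O | starting material
6 | 3-hydroxy-4-[(E)-3-hydroxy-3-methylbut-1-en-1-yl]benzaldehyde (not isolated) | O=Cc1ccc(/C=C/C(C)(C)O)c(O)c1 | intermediate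
7 | o-quinone methide, (4Z)-4-(3-methylbut-2-en-1-ylidene)-3-oxocyclohexa-1,5-diene-1-carbaldehyde (not isolated) | O=CC1=CC(=O)/C(=C\C=C(C)C)C=C1 | intermediate
8 | 2,2-dimethyl-2H-chromene-7-carbaldehyde | CC1(C)C=Cc2ccc(C=O)cc2O1 | intermediate
9 | (E)-3-(2,2-dimethyl-2H-chromen-7-yl)-1-[2,4,6-trihydroxy-3,5-bis(3-methylbut-2-en-1-yl)phenyl]prop-2-en-1-one (not isolated) | CC(C)=CCc1c(O)c(CC=C(C)C)c(O)c(C(=O)/C=C/c2ccc3c(c2)OC(C)(C)C=C3)c1O | intermediate
10 | (±)-2-(2,2-dimethyl-2H-chromen-7-yl)-5,7-dihydroxy-6,8-diprenylchroman-4-one (racemic, 2S drawn; not isolated) | CC(C)=CCc1c(O)c(CC=C(C)C)c2O[C@@H](CC(=O)c2c1O)c1ccc2c(c1)OC(C)(C)C=C2 | intermediate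
11 | (±)-trans-2-(2,2-dimethyl-2H-chromen-7-yl)-3,5,7-trihydroxy-6,8-diprenylchroman-4-one (racemic, 2R,3R drawn; not isolated) | CC1(C)C=Cc2ccc(cc2O1)[C@@H]1[C@H](C(=O)c2c(O)c(CC=C(C)C)c(O)c(CC=C(C)C)c2O1)O | intermediate
12 | 2-(2,2-dimethyl-2H-chromen-7-yl)-3,5,7-trihydroxy-6,8-bis(3-methylbut-2-en-1-yl)-4H-chromen-4-one (achiral) | CC(C)=CCc1c(O)c(CC=C(C)C)c2oc(-c3ccc4c(c3)OC(C)(C)C=C4)c(O)c(=O)c2c1O | target

**Total step count:** 3. **Longest linear sequence:** 2 (step 1 → step 3, or step 2 → step 3).

**Steps most likely to fail**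

Step 3 is the highest risk. The electron-rich ketone 3 may condense slowly. Five-ring closure could give the aurone. The diprenylated phloroglucinol ring or the finished flavonol could also be over-oxidised in alkaline peroxide. The fallback sets out from 3 and comes back at 12, and it replaces the unprotected cascade by a protected, stepwise sequence. MOMCl/K2CO3 in acetone converts 3 into 2-hydroxy-4,6-bis(methoxymethoxy)-3,5-diprenylacetophenone F3, which keeps one chelated OH. A classical KOH/EtOH Claisen–Schmidt condensation with 8 gives the isolable (E)-3-(2,2-dimethyl-2H-chromen-7-yl)-1-[2-hydroxy-4,6-bis(methoxymethoxy)-3,5-diprenylphenyl]prop-2-en-1-one F4. NaOH/H2O2 in MeOH then gives the target's 5,7-bis(methoxymethyl) ether F5, separated from any aurone. Catalytic HCl in MeOH at 40 °C removes both acetals to give 12.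

Step 1 is likely to give a statistical mixture of mono-, gem-di-, tri-C-prenylated and O-prenylated products, so about 30–40 % of 3 after chromatography is realistic. The fallback sets out from 1 (with 2) and comes back at 3, and it replaces direct C-alkylation by O-alkylation followed by an O→C shift. K2CO3 in refluxing acetone gives 2-hydroxy-4,6-bis(prenyloxy)acetophenone F1. Montmorillonite K10 in CH2Cl2 then moves both prenyl groups by formal [1,3]-shift to the only free ring carbons, C3 and C5, giving 3.

Step 2 may stall at the (E)-alcohol 6 or its 1,3-diene, because the para-formyl group slows ionisation, and the acid may oligomerise the chromene. The fallback sets out from 4 and comes back at 8, and it reaches the o-quinone methide by oxidation instead of dehydration. Stille coupling of 4 with tributyl(3-methylbut-2-en-1-yl)stannane (Pd(PPh3)4, DMF, 90 °C) gives 3-hydroxy-4-prenylbenzaldehyde F2. DDQ in refluxing toluene abstracts the benzylic hydride to give the same intermediate 7, which electrocyclises to 8.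

**Further compounds**
F1 | step 1 | 2-hydroxy-4,6-bis(prenyloxy)acetophenone | CC(=O)c1c(O)cc(OCC=C(C)C)cc1OCC=C(C)C
F2 | step 2 | 3-hydroxy-4-prenylbenzaldehyde | CC(C)=CCc1ccc(C=O)cc1O
F3 | step 3 | 2-hydroxy-4,6-bis(methoxymethoxy)-3,5-diprenylacetophenone | CC(=O)c1c(O)c(CC=C(C)C)c(OCOC)c(CC=C(C)C)c1OCOC
F4 | step 3 | (E)-3-(2,2-dimethyl-2H-chromen-7-yl)-1-[2-hydroxy-4,6-bis(methoxymethoxy)-3,5-diprenylphenyl]prop-2-en-1-one | COCOc1c(CC=C(C)C)c(OCOC)c(C(=O)/C=C/c2ccc3c(c2)OC(C)(C)C=C3)c(O)c1CC=C(C)C
F5 | step 3 | 5,7-bis(methoxymethyl) ether of the target | COCOc1c(CC=C(C)C)c(OCOC)c2c(=O)c(O)c(-c3ccc4c(c3)OC(C)(C)C=C4)oc2c1CC=C(C)C
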